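**Retrosynthetic overview**

1. The last C–C bond made is the allylic CH2–CH= bond next to the free acid. It is formed by a three-component union of a primary alkylzinc (furan, methyl ester, stereocentre and E-alkene already in place), CO2 and a C9 silyl alkyne on nickel, which also makes the C–CO2H bond and sets the alkene geometry.
2. The enabling feature is the α-alkylidene carboxyl unit HC=C(CO2H): the carboxyl carbon and the β-CH2 chain are cis on the C=C. This maps onto the Ni–C=C–C(=O)–O ring of an oxanickelacyclopentenone, with Ni in the place of the incoming chain. A silyl group on the alkyne carbon that becomes the vinylic CH fixes the regiochemistry and is removed by fluoride.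
3. The methyl (Z)-enoate on the furan side has the same feature and is built earlier by the same reaction (furylethylzinc + CO2 + silyl alkyne), then O-methylated.
4. The (E)-trisubstituted alkene comes from a Johnson–Claisen rearrangement, and the extra carboxyl carbon is excised by Barton iododecarboxylation. Both silyl alkynes come from methyl ketones, and the stereocentre comes from ring-opening ozonolysis of (S)-limonene.
5. Rings: the furan is bought and no ring of the target is formed. Two transient five-membered nickelalactones appear (steps 4 and 12) and are opened in the same flask.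

Key step: step 12

Assumption: commercial (S)-(−)-limonene of high enantiomeric purity is used; the single stereocentre of the target is carried over from it unchanged, so its purity sets that of the product.

**Route**

Step 1
Reactants: 1 (S)-(−)-limonene
Product: 3 (5S)-7,7-dimethoxy-5-(prop-1-en-2-yl)heptan-2-one, via keto aldehyde 2 (not isolated)
Conditions: O3 (1 equiv), CH2Cl2/MeOH, −78 °C; Me2S, −78 °C → rt; then TsOH·H2O (cat.), MeOH, rt
Reagents that add atoms: ozone, [O-][O+]=O; methanol, CO
Why: Ozonolysis with reductive work-up should cleave the electron-richer trisubstituted ring alkene well before the isopropenyl group at −78 °C, and acidic methanol acetalises only the aldehyde; the stereocentre is not touched.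

Step 2
Reactants: 3 (5S)-7,7-dimethoxy-5-(prop-1-en-2-yl)heptan-2-one
Product: 6 benzyl[(5S)-7,7-dimethoxy-5-(prop-1-en-2-yl)hept-1-yn-1-yl]dimethylsilane, via enol phosphate 4 (not isolated), via lithium acetylide 5 (not isolated)
Conditions: LDA (1.1 equiv), THF, −78 °C; ClP(O)(OEt)2, −78 °C → rt; LDA (2.3 equiv), −78 °C → rt; BnMe2SiCl, −78 °C → rt
Reagents that add atoms: benzylchlorodimethylsilane, C[Si](C)(Cl)Cc1ccccc1
Why: Kinetic enolisation at CH3, O-phosphorylation and base-induced elimination of the enol phosphate (methyl ketone → terminal alkyne) give the acetylide, which is C-silylated in the same flask; the acetal and the remote stereocentre are inert to LDA.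

Step 3
Reactants: 7 2-(furan-3-yl)ethanol
Product: 8 3-(2-iodoethyl)furan
Conditions: I2, PPh3, imidazole, CH2Cl2, 0 °C → rt
Reagents that add atoms: iodine, II
Why: Appel-type iodination of a primary alcohol runs under near-neutral conditions that the acid-sensitive furan tolerates.

Step 4
Reactants: 6 benzyl[(5S)-7,7-dimethoxy-5-(prop-1-en-2-yl)hept-1-yn-1-yl]dimethylsilane; 8 3-(2-iodoethyl)furan
Product: 11 (2E)-3-[benzyl(dimethyl)silyl]-2-[(3S)-5,5-dimethoxy-3-(prop-1-en-2-yl)pentyl]-5-(furan-3-yl)pent-2-enoic acid, via furylethylzinc iodide 9 (not isolated), via nickelalactone 10 (not isolated)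
Conditions: 8, Zn dust (activated), LiCl, THF, 25–40 °C (gives 9); 6, Ni(cod)2 (1.0 equiv), DBU (2.0 equiv), CO2 (1 atm), THF, 0 °C (gives 10); then 9 (3 equiv), 0 °C → rt; cold pH 3 aqueous work-up
Reagents that add atoms: carbon dioxide, O=C=O
Why: This is a nickel-mediated alkylative carboxylation of a silyl alkyne: oxidative cyclisation of Ni(0)/DBU, CO2 and 6 puts CO2 on the alkyne carbon remote from silicon, and transmetalation/reductive elimination delivers the furylethyl group to the silicon-bearing carbon cis to the carboxylate, which fixes the geometry; acetal, isopropenyl group and furan are inert.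

Step 5
Reactants: 11 (2E)-3-[benzyl(dimethyl)silyl]-2-[(3S)-5,5-dimethoxy-3-(prop-1-en-2-yl)pentyl]-5-(furan-3-yl)pent-2-enoic acid
Product: 12 methyl (2E)-3-[benzyl(dimethyl)silyl]-2-[(3S)-5,5-dimethoxy-3-(prop-1-en-2-yl)pentyl]-5-(furan-3-yl)pent-2-enoate
Conditions: MeI, K2CO3, DMF, rt
Reagents that add atoms: iodomethane, CI
Why: O-Alkylation of the carboxylate (SN2 on MeI) is insensitive to the crowding of the tetrasubstituted acrylic acid and leaves acetal, furan and vinylsilane alone.

Step 6
Reactants: 12 methyl (2E)-3-[benzyl(dimethyl)silyl]-2-[(3S)-5,5-dimethoxy-3-(prop-1-en-2-yl)pentyl]-5-(furan-3-yl)pent-2-enoate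
Product: 13 methyl (2E)-3-[benzyl(dimethyl)silyl]-5-(furan-3-yl)-2-[(3S)-5-oxo-3-(prop-1-en-2-yl)pentyl]pent-2-enoate
Conditions: TsOH·H2O (cat.), acetone/H2O, rt
Reagents that add atoms: water, O
Why: Mild acid-catalysed hydrolysis of the dimethyl acetal should not protodesilylate the electron-poor vinylsilane, and the stereocentre is β to the new aldehyde and cannot epimerise.

Step 7
Reactants: 13 methyl (2E)-3-[benzyl(dimethyl)silyl]-5-(furan-3-yl)-2-[(3S)-5-oxo-3-(prop-1-en-2-yl)pentyl]pent-2-enoate
Product: 14 methyl (2E)-3-[benzyl(dimethyl)silyl]-5-(furan-3-yl)-2-[(3S)-5-hydroxy-6-methyl-3-(prop-1-en-2-yl)hept-6-en-1-yl]pent-2-enoate (both carbinol epimers)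
Conditions: CH2=C(CH3)MgBr (1.2 equiv), THF, −78 °C; aq. NH4Cl
Reagents that add atoms: isopropenylmagnesium bromide, C=C(C)[Mg]Br
Why: Grignard 1,2-addition to the aldehyde should be far faster at −78 °C than attack on the shielded tetrasubstituted methyl enoate; the new carbinol centre is formed unselectively and is destroyed in step 8.

Step 8
Reactants: 14 methyl (2E)-3-[benzyl(dimethyl)silyl]-5-(furan-3-yl)-2-[(3S)-5-hydroxy-6-methyl-3-(prop-1-en-2-yl)hept-6-en-1-yl]pent-2-enoate
Product: 16 methyl (2E)-3-[benzyl(dimethyl)silyl]-2-[(3S,5E)-9-ethoxy-6-methyl-9-oxo-3-(prop-1-en-2-yl)non-5-en-1-yl]-5-(furan-3-yl)pent-2-enoate, via ketene acetal 15 (not isolated)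
Conditions: CH3C(OEt)3 (excess), EtCO2H (cat.), 135 °C, EtOH distilled off
Reagents that add atoms: triethyl orthoacetate, CC(OCC)(OCC)OCC
Why: The Johnson–Claisen rearrangement passes through a chair transition state with the carbinol substituent equatorial, which should give the (E)-trisubstituted alkene from both carbinol epimers.

Step 9
Reactants: 16 methyl (2E)-3-[benzyl(dimethyl)silyl]-2-[(3S,5E)-9-ethoxy-6-methyl-9-oxo-3-(prop-1-en-2-yl)non-5-en-1-yl]-5-(furan-3-yl)pent-2-enoate
Product: 17 (4E,7S,10E)-11-[benzyl(dimethyl)silyl]-13-(furan-3-yl)-10-(methoxycarbonyl)-4-methyl-7-(prop-1-en-2-yl)trideca-4,10-dienoic acid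
Conditions: LiOH (1.5 equiv), THF/H2O, 0 °C → rt; dilute HCl to pH 3
Reagents that add atoms: lithium hydroxide, [Li+].[OH-]
Why: Saponification of the unhindered saturated ethyl ester should be much faster than that of the conjugated, tetrasubstituted β-silyl methyl enoate.

Step 10
Reactants: 17 (4E,7S,10E)-11-[benzyl(dimethyl)silyl]-13-(furan-3-yl)-10-(methoxycarbonyl)-4-methyl-7-(prop-1-en-2-yl)trideca-4,10-dienoic acid
Product: 19 methyl (2E)-3-[benzyl(dimethyl)silyl]-5-(furan-3-yl)-2-[(3S,5E)-8-iodo-6-methyl-3-(prop-1-en-2-yl)oct-5-en-1-yl]pent-2-enoate, via Barton ester 18 (not isolated)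
Conditions: 1-hydroxypyridine-2(1H)-thione, DCC, DMAP (cat.), CH2Cl2, 0 °C → rt, dark; then CHI3 (3 equiv), hν (tungsten lamp), rt
Reagents that add atoms: iodoform, IC(I)I
Why: In this Barton iododecarboxylation the thiohydroxamate ester fragments to a primary alkyl radical that should abstract iodine from iodoform faster than it cyclises or adds to the furan, so the carboxyl carbon is excised and the iodide sits on the carbon that enters the key bond.

Step 11
Reactants: 20 6-methylhept-5-en-2-one
Product: 23 benzyl(dimethyl)(6-methylhept-5-en-1-yn-1-yl)silane, via enol phosphate 21 (not isolated), via lithium acetylide 22 (not isolated)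
Conditions: LDA (1.1 equiv), THF, −78 °C; ClP(O)(OEt)2, −78 °C → rt; LDA (2.3 equiv), −78 °C → rt; BnMe2SiCl, −78 °C → rt
Reagents that add atoms: benzylchlorodimethylsilane, C[Si](C)(Cl)Cc1ccccc1
Why: This is the same methyl ketone → silyl alkyne sequence as step 2 (enol phosphate elimination, acetylide silylation), and the trisubstituted alkene is inert to it.

Step 12
Reactants: 19 methyl (2E)-3-[benzyl(dimethyl)silyl]-5-(furan-3-yl)-2-[(3S,5E)-8-iodo-6-methyl-3-(prop-1-en-2-yl)oct-5-en-1-yl]pent-2-enoate; 23 benzyl(dimethyl)(6-methylhept-5-en-1-yn-1-yl)silane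
Product: 26 (2E,6E,9S,12E)-3,13-bis[benzyl(dimethyl)silyl]-15-(furan-3-yl)-12-(methoxycarbonyl)-6-methyl-2-(4-methylpent-3-en-1-yl)-9-(prop-1-en-2-yl)pentadeca-2,6,12-trienoic acid, via alkylzinc iodide 24 (not isolated), via nickelalactone 25 (not isolated)
Conditions: 19, Zn dust (activated), LiCl, THF, 40 °C (gives 24); 23 (2 equiv), Ni(cod)2 (2 equiv), DBU (4 equiv), CO2 (1 atm), THF, 0 °C (gives 25); then 24 (1 equiv), 0 °C → rt; dilute HCl
Reagents that add atoms: carbon dioxide, O=C=O
Why: Ni(0)/DBU, CO2 and silyl alkyne 23 undergo oxidative cyclisation to the oxanickelacyclopentenone 25, with the new C–CO2 bond at the alkyne carbon remote from silicon and nickel on the silicon-bearing carbon (steric demand of the silyl group and the favoured α-silyl C–Ni bond); transmetalation with the primary alkylzinc iodide 24 and C(sp2)–C(sp3) reductive elimination then join the two halves with retention. The closest known reaction type is the nickel-mediated alkylative carboxylation of silyl alkynes with CO2 and organozinc reagents, which gives β-silyl acrylic acids of this substitution pattern. The only ring closed is the transient five-membered nickelacycle (oxidative cyclisation of alkyne, CO2 and Ni), and it is opened again in the same operation; no ring of the target is formed. No stereocentre is created: the alkene geometry follows from syn addition of Ni and CO2 across the alkyne, so the incoming chain ends cis to CO2H, and the existing (S) centre is remote and untouched. The step needs regioselectivity (secured by the silyl group), transmetalation at nickel in preference to reaction of the zinc reagent with CO2 or the methyl ester (alkylzinc halides should be inert to both at 0 °C), and reductive elimination faster than β-hydride elimination (favoured by the donor DBU ligands and the acceptor carboxylate on nickel). Because the acid is made from CO2 it is free while the other carboxyl group stays a methyl ester, so no protecting-group exchange is needed.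

Step 13
Reactants: 26 (2E,6E,9S,12E)-3,13-bis[benzyl(dimethyl)silyl]-15-(furan-3-yl)-12-(methoxycarbonyl)-6-methyl-2-(4-methylpent-3-en-1-yl)-9-(prop-1-en-2-yl)pentadeca-2,6,12-trienoic acid
Product: 27 (2Z,6E,9S,12Z)-15-(furan-3-yl)-12-(methoxycarbonyl)-6-methyl-2-(4-methylpent-3-en-1-yl)-9-(prop-1-en-2-yl)pentadeca-2,6,12-trienoic acid (CNP0201108.1)
Conditions: TBAF (1 M in THF, excess), THF, 0 °C → rt; pH 3 buffer
Reagents that add atoms: none
Why: In this fluoride-induced protodesilylation of the two benzyl(dimethyl)silyl alkenes, fluoride expels the benzyl group and the resulting fluorosilyl alkene is cleaved at C(sp2)–Si with retention of geometry, while the methyl ester should survive the short room-temperature treatment.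

**Compound list**

1 | (S)-(−)-limonene [(4S)-1-methyl-4-(prop-1-en-2-yl)cyclohex-1-ene] | CC1=CC[C@H](CC1)C(C)=C | starting material
2 | (3S)-6-oxo-3-(prop-1-en-2-yl)heptanal | C=C(C)[C@H](CC=O)CCC(C)=O | intermediate
3 | (5S)-7,7-dimethoxy-5-(prop-1-en-2-yl)heptan-2-one | C=C(C)[C@H](CC(OC)OC)CCC(C)=O | intermediate
4 | diethyl (5S)-7,7-dimethoxy-5-(prop-1-en-2-yl)hept-1-en-2-yl phosphate | C=C(C)[C@H](CC(OC)OC)CCC(=C)OP(=O)(OCC)OCC | intermediate
5 | [(5S)-7,7-dimethoxy-5-(prop-1-en-2-yl)hept-1-yn-1-yl]lithium | C=C(C)[C@H](CC(OC)OC)CCC#C[Li] | intermediate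
6 | benzyl[(5S)-7,7-dimethoxy-5-(prop-1-en-2-yl)hept-1-yn-1-yl]dimethylsilane | C=C(C)[C@H](CC(OC)OC)CCC#C[Si](C)(C)Cc1ccccc1 | intermediate
7 | 2-(furan-3-yl)ethanol | OCCc1ccoc1 | starting material
8 | 3-(2-iodoethyl)furan | ICCc1ccoc1 | intermediate
9 | [2-(furan-3-yl)ethyl]zinc iodide | I[Zn]CCc1ccoc1 | intermediate
10 | oxanickelacyclopentenone from 6 and CO2 (Ni on the silyl-bearing carbon; bis-DBU adduct, DBU written as separate components) | C=C(C)[C@H](CC(OC)OC)CCC1=C([Si](C)(C)Cc2ccccc2)[Ni]OC1=O.C1CCC2=NCCCN2CC1.C1CCC2=NCCCN2CC1 | intermediate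
11 | (2E)-3-[benzyl(dimethyl)silyl]-2-[(3S)-5,5-dimethoxy-3-(prop-1-en-2-yl)pentyl]-5-(furan-3-yl)pent-2-enoic acid (furylethyl cis to CO2H) | C=C(C)[C@H](CC(OC)OC)CC/C(=C(/CCc1ccoc1)[Si](C)(C)Cc1ccccc1)C(=O)O | intermediate
12 | methyl (2E)-3-[benzyl(dimethyl)silyl]-2-[(3S)-5,5-dimethoxy-3-(prop-1-en-2-yl)pentyl]-5-(furan-3-yl)pent-2-enoate | C=C(C)[C@H](CC(OC)OC)CC/C(=C(/CCc1ccoc1)[Si](C)(C)Cc1ccccc1)C(=O)OC | intermediate
13 | methyl (2E)-3-[benzyl(dimethyl)silyl]-5-(furan-3-yl)-2-[(3S)-5-oxo-3-(prop-1-en-2-yl)pentyl]pent-2-enoate | C=C(C)[C@H](CC=O)CC/C(=C(/CCc1ccoc1)[Si](C)(C)Cc1ccccc1)C(=O)OC | intermediate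
14 | methyl (2E)-3-[benzyl(dimethyl)silyl]-5-(furan-3-yl)-2-[(3S)-5-hydroxy-6-methyl-3-(prop-1-en-2-yl)hept-6-en-1-yl]pent-2-enoate (both carbinol epimers) | C=C(C)[C@H](CC(O)C(C)=C)CC/C(=C(/CCc1ccoc1)[Si](C)(C)Cc1ccccc1)C(=O)OC | intermediate
15 | 1-ethoxyvinyl ether of 14 (mixed ketene acetal) | C=C(C)[C@H](CC(OC(=C)OCC)C(C)=C)CC/C(=C(/CCc1ccoc1)[Si](C)(C)Cc1ccccc1)C(=O)OC | intermediate
16 | methyl (2E)-3-[benzyl(dimethyl)silyl]-2-[(3S,5E)-9-ethoxy-6-methyl-9-oxo-3-(prop-1-en-2-yl)non-5-en-1-yl]-5-(furan-3-yl)pent-2-enoate | C=C(C)[C@H](C/C=C(\C)CCC(=O)OCC)CC/C(=C(/CCc1ccoc1)[Si](C)(C)Cc1ccccc1)C(=O)OC | intermediate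
17 | (4E,7S,10E)-11-[benzyl(dimethyl)silyl]-13-(furan-3-yl)-10-(methoxycarbonyl)-4-methyl-7-(prop-1-en-2-yl)trideca-4,10-dienoic acid | C=C(C)[C@H](C/C=C(\C)CCC(=O)O)CC/C(=C(/CCc1ccoc1)[Si](C)(C)Cc1ccccc1)C(=O)OC | intermediate
18 | 2-thioxopyridin-1(2H)-yl ester of 17 (Barton ester) | C=C(C)[C@H](C/C=C(\C)CCC(=O)ON1C=CC=CC1=S)CC/C(=C(/CCc1ccoc1)[Si](C)(C)Cc1ccccc1)C(=O)OC | intermediate
19 | methyl (2E)-3-[benzyl(dimethyl)silyl]-5-(furan-3-yl)-2-[(3S,5E)-8-iodo-6-methyl-3-(prop-1-en-2-yl)oct-5-en-1-yl]pent-2-enoate | C=C(C)[C@H](C/C=C(\C)CCI)CC/C(=C(/CCc1ccoc1)[Si](C)(C)Cc1ccccc1)C(=O)OC | intermediate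
20 | 6-methylhept-5-en-2-one | CC(=O)CCC=C(C)C | starting material
21 | diethyl 6-methylhepta-1,5-dien-2-yl phosphate | C=C(CCC=C(C)C)OP(=O)(OCC)OCC | intermediate
22 | (6-methylhept-5-en-1-yn-1-yl)lithium | [Li]C#CCCC=C(C)C | intermediate
23 | benzyl(dimethyl)(6-methylhept-5-en-1-yn-1-yl)silane | C[Si](C)(Cc1ccccc1)C#CCCC=C(C)C | intermediate
24 | alkylzinc iodide from 19 (ZnI in place of I) | C=C(C)[C@H](C/C=C(\C)CC[Zn]I)CC/C(=C(/CCc1ccoc1)[Si](C)(C)Cc1ccccc1)C(=O)OC | intermediate
25 | oxanickelacyclopentenone from 23 and CO2 (Ni on the silyl-bearing carbon; bis-DBU adduct, DBU written as separate components) | CC(C)=CCCC1=C([Si](C)(C)Cc2ccccc2)[Ni]OC1=O.C1CCC2=NCCCN2CC1.C1CCC2=NCCCN2CC1 | intermediate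
26 | (2E,6E,9S,12E)-3,13-bis[benzyl(dimethyl)silyl]-15-(furan-3-yl)-12-(methoxycarbonyl)-6-methyl-2-(4-methylpent-3-en-1-yl)-9-(prop-1-en-2-yl)pentadeca-2,6,12-trienoic acid | C=C(C)[C@H](C/C=C(\C)CC/C(=C(/CCC=C(C)C)C(=O)O)[Si](C)(C)Cc1ccccc1)CC/C(=C(/CCc1ccoc1)[Si](C)(C)Cc1ccccc1)C(=O)OC | intermediate
27 | (2Z,6E,9S,12Z)-15-(furan-3-yl)-12-(methoxycarbonyl)-6-methyl-2-(4-methylpent-3-en-1-yl)-9-(prop-1-en-2-yl)pentadeca-2,6,12-trienoic acid (CNP0201108.1) | C=C(C)[C@H](C/C=C(\C)CC/C=C(/CCC=C(C)C)C(=O)O)CC/C(=C/CCc1ccoc1)C(=O)OC | target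

**Step count and risks**

Total steps: 13. Longest linear sequence: 11 steps (1, 2, 4, 5, 6, 7, 8, 9, 10, 12, 13).

Steps most likely to fail:

Step 12. β-Hydride elimination from the alkyl(alkenyl)nickel intermediate, or slow zinc-to-nickel transfer of the primary alkyl group to the crowded silyl-bearing carbon, would divert the nickelalactone to simple hydrocarboxylation and waste the large fragment. The fallback sets out from alkylzinc 24 and returns at 27. Propargyl alcohol is carbomagnesiated with (4-methylpent-3-en-1-yl)magnesium bromide and catalytic CuI (anti addition through the chelated magnesium alkoxide), and the vinylmagnesium species is iodinated to give (2Z)-3-iodo-2-(4-methylpent-3-en-1-yl)prop-2-en-1-ol F1. TEMPO/PhI(OAc)2 in MeCN–water oxidises this to (2Z)-3-iodo-2-(4-methylpent-3-en-1-yl)prop-2-enoic acid F2. Negishi coupling of the sodium salt of F2 with 24 under PdCl2(dppf) should proceed with retention to the mono-silyl acid F3 (27 still carrying the benzyl(dimethyl)silyl group on the ester-side alkene). TBAF then removes that one silyl group to give 27.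

Step 4. The same competition applies, and it is aggravated because β-hydride elimination of a 2-(furan-3-yl)ethyl group on nickel gives a conjugated vinylfuran. The fallback sets out from nickelalactone 10 (formed from 6 as in step 4) and returns at 11. The Ni–C bond of 10 is cleaved with iodine (or NIS) at low temperature with retention to give (2Z)-3-[benzyl(dimethyl)silyl]-2-[(3S)-5,5-dimethoxy-3-(prop-1-en-2-yl)pentyl]-3-iodoprop-2-enoic acid F4. The sodium salt of F4 is then joined to zinc reagent 9 by a Pd(dppf)-catalysed Negishi coupling, in which the bidentate ligand suppresses β-hydride elimination, to give 11.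

Step 13. Fluoride attack at the silicon next to the carboxylate anion may be slow, and prolonged exposure to basic fluoride could cleave the methyl ester or isomerise the Z-enoate units. The fallback sets out from 26 and returns at 27. The acid is first masked with 2-(trimethylsilyl)ethanol (DCC, DMAP) as the 2-(trimethylsilyl)ethyl ester of 26 F5, so that both vinylsilanes sit on neutral enoates. A short TBAF treatment should then remove both benzyl(dimethyl)silyl groups and the silylethyl ester in one operation to give 27.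

Further compounds
F1 | step 12 | (2Z)-3-iodo-2-(4-methylpent-3-en-1-yl)prop-2-en-1-ol | OC/C(=C\I)CCC=C(C)C
F2 | step 12 | (2Z)-3-iodo-2-(4-methylpent-3-en-1-yl)prop-2-enoic acid | OC(=O)/C(=C\I)CCC=C(C)C
F3 | step 12 | (2Z,6E,9S,12E)-13-[benzyl(dimethyl)silyl]-15-(furan-3-yl)-12-(methoxycarbonyl)-6-methyl-2-(4-methylpent-3-en-1-yl)-9-(prop-1-en-2-yl)pentadeca-2,6,12-trienoic acid | C=C(C)[C@H](C/C=C(\C)CC/C=C(/CCC=C(C)C)C(=O)O)CC/C(=C(/CCc1ccoc1)[Si](C)(C)Cc1ccccc1)C(=O)OC
F4 | step 4 | (2Z)-3-[benzyl(dimethyl)silyl]-2-[(3S)-5,5-dimethoxy-3-(prop-1-en-2-yl)pentyl]-3-iodoprop-2-enoic acid | C=C(C)[C@H](CC(OC)OC)CC/C(=C(/I)[Si](C)(C)Cc1ccccc1)C(=O)O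
F5 | step 13 | 2-(trimethylsilyl)ethyl ester of 26 | C=C(C)[C@H](C/C=C(\C)CC/C(=C(/CCC=C(C)C)C(=O)OCC[Si](C)(C)C)[Si](C)(C)Cc1ccccc1)CC/C(=C(/CCc1ccoc1)[Si](C)(C)Cc1ccccc1)C(=O)OC
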